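## Retrosynthetic overview
1. Target ⇐ acetonide methanolysis and C8 equilibration of a kinetic 2‑bromo‑4‑hydroxycyclopentenone that already carries both complete side chains.
2. The cyclopentenone is the only ring made (C8–C12 bond). It comes from a Piancatelli rearrangement, a conrotatory 4π electrocyclisation of the hydroxypentadienyl cation from a 3‑bromo‑5‑alkyl‑2‑furylcarbinol. Furan C3‑Br becomes C10‑Br and furan C5 becomes C12(OH).
3. Furylcarbinol (C8–C9 bond) ⇐ 3‑bromo‑2‑furyl Grignard + C1–C8 aldehyde ester.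
4. Aldehyde ester ⇐ diacetone‑D‑galactose (gal C2, C3, C4 = C7, C6, C5) by iodination, Zn fragmentation and cross‑metathesis/hydrogenation.
5. Furan piece ⇐ 2,3‑dibromofuran + (2Z,5Z)‑octadienyl bromide (skipped diyne, cis‑semihydrogenation). Ring order: purchased furan → cyclopentenone.

Convention: prostanoid numbering is used (C1 = ester carbonyl, ring = C8–C12, C20 = chain methyl). The CIP letters at C6 and C7 change with the O‑substituents, although no bond to these centres is ever broken.

## Route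

Step 1
Reactants: 1 1-bromopent-2-yne; 2 prop-2-yn-1-ol
Product: 3 octa-2,5-diyn-1-ol
Conditions: CuI (cat.), n-Bu4NCl, K2CO3, DMF, rt
Reagents that add atoms: none
Why: Cu(I)-promoted coupling of the copper acetylide with the propargylic bromide (Jeffery-type sp–sp3 coupling) gives the skipped diyne, and no stereocentre is formed.

Step 2
Reactants: 3 octa-2,5-diyn-1-ol
Product: 4 (2Z,5Z)-octa-2,5-dien-1-ol
Conditions: H2 (1 atm), P-2 Ni (Ni(OAc)2·4H2O/NaBH4, cat.), ethylenediamine, EtOH, rt
Reagents that add atoms: none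
Why: In the Brown P-2 nickel semihydrogenation, syn delivery of H2 to each alkyne sets both Z alkenes and the diamine poison stops over-reduction.

Step 3
Reactants: 4 (2Z,5Z)-octa-2,5-dien-1-ol
Product: 5 (2Z,5Z)-1-bromoocta-2,5-diene
Conditions: CBr4, PPh3, CH2Cl2, −20 °C
Reagents that add atoms: tetrabromomethane, BrC(Br)(Br)Br
Why: The Appel reaction displaces the primary allylic oxyphosphonium by SN2 under neutral, cold conditions and keeps both Z alkenes.

Step 4
Reactants: 6 2,3-dibromofuran; 5 (2Z,5Z)-1-bromoocta-2,5-diene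
Product: 8 2,3-dibromo-5-[(2Z,5Z)-octa-2,5-dien-1-yl]furan, via furylmagnesium chloride 7 (not isolated)
Conditions: TMPMgCl·LiCl (1.1 equiv), THF, −40 °C; Li2CuCl4 (5 mol %), then 5, −40 → 0 °C
Reagents that add atoms: none
Why: Knochel–Hauser magnesiation takes the most acidic α‑H (C5) and the Mg species does not undergo halogen dance, and the Kochi-type Cu-catalysed coupling run with all the Grignard present (cuprate regime) favours α (SN2) attack on the primary allylic bromide with retention of Z geometry.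

Step 5
Reactants: 9 1,2:3,4-di-O-isopropylidene-α-D-galactopyranose
Product: 10 6-deoxy-6-iodo-1,2:3,4-di-O-isopropylidene-α-D-galactopyranose
Conditions: I2, PPh3, imidazole, toluene, 80 °C
Reagents that add atoms: iodine, II
Why: Garegg–Samuelsson iodination converts the only free (primary) hydroxyl and touches no stereocentre.

Step 6
Reactants: 10 6-deoxy-6-iodo-1,2:3,4-di-O-isopropylidene-α-D-galactopyranose
Product: 11 5,6-dideoxy-3,4-O-isopropylidene-aldehydo-L-arabino-hex-5-enose
Conditions: activated Zn dust, THF–H2O (9:1), sonication, 40 °C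
Reagents that add atoms: none
Why: In the Bernet–Vasella reductive fragmentation the C6 organozinc expels ring O5 to give the vinyl group, the freed C1 hemiacetal loses acetone to give the aldehyde and the free 2‑OH, and gal C2, C3, C4 (= C7, C6, C5) pass through unchanged.

Step 7
Reactants: 11 5,6-dideoxy-3,4-O-isopropylidene-aldehydo-L-arabino-hex-5-enose
Product: 12 5,6-dideoxy-3,4-O-isopropylidene-2-O-triethylsilyl-aldehydo-L-arabino-hex-5-enose
Conditions: TESCl, imidazole, CH2Cl2, 0 °C (on crude 11)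
Reagents that add atoms: chlorotriethylsilane, CC[Si](Cl)(CC)CC
Why: Silyl ether formation masks the α‑hydroxyl temporarily, which stops dimerisation of the α‑hydroxy aldehyde and saves an equivalent of Grignard in step 9.

Step 8
Reactants: 12 5,6-dideoxy-3,4-O-isopropylidene-2-O-triethylsilyl-aldehydo-L-arabino-hex-5-enose; 13 methyl but-3-enoate
Product: 15 methyl (5S,6S,7R)-5,6-(isopropylidenedioxy)-8-oxo-7-(triethylsilyloxy)octanoate, via cross-metathesis enoate 14 (not isolated)
Conditions: 13 (3 equiv), Hoveyda–Grubbs II (3 mol %), CH2Cl2, 40 °C; solvent switch to EtOAc, Pd/C, H2 (1 atm), rt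
Reagents that add atoms: none
Why: Olefin cross-metathesis of the 4‑vinyldioxolane (type II) with the type I butenoate adds C3–C1, and the one-pot hydrogenation saturates whichever alkene isomer is formed without touching the aldehyde, TES ether or acetonide.

Step 9
Reactants: 8 2,3-dibromo-5-[(2Z,5Z)-octa-2,5-dien-1-yl]furan; 15 methyl (5S,6S,7R)-5,6-(isopropylidenedioxy)-8-oxo-7-(triethylsilyloxy)octanoate
Product: 18 methyl (5S,6R,7S)-8-[3-bromo-5-((2Z,5Z)-octa-2,5-dien-1-yl)furan-2-yl]-7,8-dihydroxy-5,6-(isopropylidenedioxy)octanoate (C8 epimers), via furyl Grignard 16 (not isolated), via TES carbinol 17 (not isolated)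
Conditions: 8, i-PrMgCl·LiCl (1.05 equiv), THF, −40 °C; 15, −40 → −10 °C; AcOH, then TBAF, 0 °C
Reagents that add atoms: none
Why: Turbo-Grignard Br/Mg exchange occurs only at the α (C2) bromine, 1,2‑addition to the aldehyde is much faster than attack on the ester, the C8 configuration is irrelevant because C8 is ionised in step 10, and buffered fluoride frees the C7‑OH needed for stereocontrol.

Step 10
Reactants: 18 methyl (5S,6R,7S)-8-[3-bromo-5-((2Z,5Z)-octa-2,5-dien-1-yl)furan-2-yl]-7,8-dihydroxy-5,6-(isopropylidenedioxy)octanoate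
Product: 20 methyl (5S,6R,7S,8S,12S,14Z,17Z)-10-bromo-7,12-dihydroxy-5,6-(isopropylidenedioxy)-9-oxoprosta-10,14,17-trienoate (C12-OH trans to the C8 chain), via hydroxypentadienyl cation 19 (not isolated)
Conditions: ZnCl2 (2 equiv), 1,4-dioxane–H2O (4:1), 80 °C
Reagents that add atoms: water, O
Why: In this Piancatelli rearrangement, ionisation of C8‑OH, addition of water at the alkylated furan C5 and ring opening give 19, whose conrotatory 4π electrocyclisation (C7 and the C12 oxygen both outside) forms C8–C12 with C12‑OH trans to the C8 chain, while the free C7‑OH held syn-coplanar with the C9 oxygen in a six-membered Zn chelate/H-bond (a Fráter–Seebach-type arrangement) is expected to direct bond formation anti to the C6 dioxolane, giving 8S,12S, with the furan C3‑Br becoming the C10 vinyl bromide.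

Step 11
Reactants: 20 methyl (5S,6R,7S,8S,12S,14Z,17Z)-10-bromo-7,12-dihydroxy-5,6-(isopropylidenedioxy)-9-oxoprosta-10,14,17-trienoate
Product: 21 methyl (5S,6R,7S,8R,12S,14Z,17Z)-10-bromo-7,12-dihydroxy-5,6-(isopropylidenedioxy)-9-oxoprosta-10,14,17-trienoate (carbon chains trans; C12-OH cis to the C8 chain)
Conditions: DBU (0.2 equiv), CH2Cl2, 0 °C → rt; recovered 20 recycled
Reagents that add atoms: none
Why: Base-catalysed epimerisation through the cross-conjugated dienolate affects only the enolisable C8, the equilibrium should favour the isomer with the two carbon chains trans and C12‑OH able to hydrogen-bond to O7 so that C8 becomes R under control of C12, and a catalytic amidine at or below rt limits retro-aldol and E1cB loss of O7 or O12.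

Step 12
Reactants: 21 methyl (5S,6R,7S,8R,12S,14Z,17Z)-10-bromo-7,12-dihydroxy-5,6-(isopropylidenedioxy)-9-oxoprosta-10,14,17-trienoate
Product: 22 methyl (5S,6S,7S,8R,12S,14Z,17Z)-10-bromo-5,6,7,12-tetrahydroxy-9-oxoprosta-10,14,17-trienoate (target)
Conditions: TsOH·H2O (10 mol %), MeOH, rt
Reagents that add atoms: none
Why: Acid-catalysed transketalisation to methanol removes the acetonide, methanol as solvent holds the 5‑hydroxy ester open against δ‑lactonisation, and the C12 carbinol is acid-tolerant because its cation would be destabilised by the enone.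

## Compound list
1 | 1-bromopent-2-yne | CCC#CCBr | starting material
2 | prop-2-yn-1-ol | OCC#C | starting material
3 | octa-2,5-diyn-1-ol | CCC#CCC#CCO | intermediate
4 | (2Z,5Z)-octa-2,5-dien-1-ol | CC/C=C\C/C=C\CO | intermediate
5 | (2Z,5Z)-1-bromoocta-2,5-diene | CC/C=C\C/C=C\CBr | intermediate
6 | 2,3-dibromofuran | Brc1ccoc1Br | starting material
7 | (4,5-dibromofuran-2-yl)magnesium chloride (LiCl complex) | Cl[Mg]c1cc(Br)c(Br)o1 | intermediate
8 | 2,3-dibromo-5-[(2Z,5Z)-octa-2,5-dien-1-yl]furan | CC/C=C\C/C=C\Cc1cc(Br)c(Br)o1 | intermediate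
9 | 1,2:3,4-di-O-isopropylidene-α-D-galactopyranose | OC[C@H]1O[C@@H]2OC(C)(C)O[C@@H]2[C@H]3OC(C)(C)O[C@@H]13 | starting material
10 | 6-deoxy-6-iodo-1,2:3,4-di-O-isopropylidene-α-D-galactopyranose | IC[C@H]1O[C@@H]2OC(C)(C)O[C@@H]2[C@H]3OC(C)(C)O[C@@H]13 | intermediate
11 | 5,6-dideoxy-3,4-O-isopropylidene-aldehydo-L-arabino-hex-5-enose | O=C[C@H](O)[C@H]1OC(C)(C)O[C@H]1C=C | intermediate
12 | 2-O-triethylsilyl ether of 11 | O=C[C@H](O[Si](CC)(CC)CC)[C@H]1OC(C)(C)O[C@H]1C=C | intermediate
13 | methyl but-3-enoate | C=CCC(=O)OC | starting material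
14 | methyl (3E,5S,6S,7R)-5,6-(isopropylidenedioxy)-8-oxo-7-(triethylsilyloxy)oct-3-enoate | O=C[C@H](O[Si](CC)(CC)CC)[C@H]1OC(C)(C)O[C@H]1/C=C/CC(=O)OC | intermediate
15 | methyl (5S,6S,7R)-5,6-(isopropylidenedioxy)-8-oxo-7-(triethylsilyloxy)octanoate | O=C[C@H](O[Si](CC)(CC)CC)[C@H]1OC(C)(C)O[C@H]1CCCC(=O)OC | intermediate
16 | [3-bromo-5-((2Z,5Z)-octa-2,5-dien-1-yl)furan-2-yl]magnesium chloride | CC/C=C\C/C=C\Cc1cc(Br)c([Mg]Cl)o1 | intermediate
17 | methyl (5S,6S,7S)-8-[3-bromo-5-((2Z,5Z)-octa-2,5-dien-1-yl)furan-2-yl]-8-hydroxy-5,6-(isopropylidenedioxy)-7-(triethylsilyloxy)octanoate (C8 epimers) | CC/C=C\C/C=C\Cc1cc(Br)c(o1)C(O)[C@H](O[Si](CC)(CC)CC)[C@H]2OC(C)(C)O[C@H]2CCCC(=O)OC | intermediate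
18 | methyl (5S,6R,7S)-8-[3-bromo-5-((2Z,5Z)-octa-2,5-dien-1-yl)furan-2-yl]-7,8-dihydroxy-5,6-(isopropylidenedioxy)octanoate (C8 epimers) | CC/C=C\C/C=C\Cc1cc(Br)c(o1)C(O)[C@H](O)[C@H]2OC(C)(C)O[C@H]2CCCC(=O)OC | intermediate
19 | 10-bromo-9,12-dihydroxypentadienyl cation (C8–C12 open; C7 outside; C9 and C12 cis on C10=C11) | CC/C=C\C/C=C\CC(=[OH+])/C=C(Br)\C(O)=C\[C@H](O)[C@H]1OC(C)(C)O[C@H]1CCCC(=O)OC | intermediate
20 | kinetic cyclopentenone, (5S,6R,7S,8S,12S) | CC/C=C\C/C=C\C[C@@]1(O)C=C(Br)C(=O)[C@H]1[C@H](O)[C@H]2OC(C)(C)O[C@H]2CCCC(=O)OC | intermediate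
21 | equilibrated cyclopentenone, (5S,6R,7S,8R,12S) | CC/C=C\C/C=C\C[C@@]1(O)C=C(Br)C(=O)[C@@H]1[C@H](O)[C@H]2OC(C)(C)O[C@H]2CCCC(=O)OC | intermediate
22 | methyl (5S,6S,7S,8R,12S,14Z,17Z)-10-bromo-5,6,7,12-tetrahydroxy-9-oxoprosta-10,14,17-trienoate | CC/C=C\C/C=C\C[C@@]1(O)C=C(Br)C(=O)[C@@H]1[C@H](O)[C@@H](O)[C@@H](O)CCCC(=O)OC | target

## Step count and risks
Total steps: 12. Longest linear sequence: 8 (steps 5–12; the branch through steps 1–4 and 9–12 is also 8).

**Risk 1 (step 10).**
- The carbinol is deactivated by the β‑oxygen and the 3‑Br.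
- The cation can be diverted by a 1,2‑hydride shift from C7 or by proton loss at C13.
- The acetonide may partly hydrolyse.
- The direction of conrotation rests on the C7‑OH chelate model; without the chelate, closure anti to C6 in the H‑inside conformer would give the 8R,12R ring.

The fallback replaces the electrocyclisation by oxidative furan opening and intramolecular aldol closure. It sets out from 17, which is isolated by omitting TBAF in the step 9 work-up. Ionic reduction of the furylic hydroxyl (Et3SiH, TFA, CH2Cl2, −40 °C) gives methyl (5S,6S,7S)-8-[3-bromo-5-((2Z,5Z)-octa-2,5-dien-1-yl)furan-2-yl]-5,6-(isopropylidenedioxy)-7-(triethylsilyloxy)octanoate F1. Sensitised photo-oxygenation (O2, methylene blue, hν, CH2Cl2, −78 °C) exploits the much faster reaction of the furan than of the cis‑alkenes and gives the furan endoperoxide F2. Me2S reduces this to the cis‑enedione F3. Mild equilibrating base (pH 8 buffer or catalytic DBU) closes C8 onto the C12 ketone to give the 7-O-triethylsilyl ether of 21 F4, with the chains trans directly. Competing enolisation at C13 is the weak point of this sequence. AcOH/TBAF then brings the material back to the route at 21.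

**Risk 2 (step 11).** The equilibrium constant may be modest. The free β‑hydroxy ketone motifs (C7 and C12) also open retro‑aldol or elimination channels on prolonged base contact.

The fallback uses a covalent template instead of the intrinsic equilibrium. It sets out from 20, which is stirred with PhB(OH)2 (1.1 equiv), 4 Å sieves and catalytic Et3N in toluene. Only the 8R epimer has O7 and O12 on the same ring face, so only it can close a six-membered ring. The equilibrating mixture is therefore drained into the cyclic 7,12-O-phenylboronate of 21 F5. Exchange with pinacol releases the diol and returns to the route at 21.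

**Risk 3 (step 4).** α versus γ attack and retention of the Z‑allyl geometry in the Cu‑catalysed coupling of an electron‑poor furyl Grignard are not assured.

The fallback makes the C12–C13 bond first and places the bromine afterwards by a halogen dance. It sets out from 5, which alkylates 2‑furyllithium (furan, n‑BuLi, THF, −78 → 0 °C) to give 2-[(2Z,5Z)-octa-2,5-dien-1-yl]furan F6. NBS in DMF at −20 °C gives 2-bromo-5-[(2Z,5Z)-octa-2,5-dien-1-yl]furan F7. LDA (THF, −78 → −50 °C) triggers the halogen dance to [3-bromo-5-((2Z,5Z)-octa-2,5-dien-1-yl)furan-2-yl]lithium F8. This adds to 15 at −78 °C and, after an AcOH quench, comes back to the route at 17.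

## Further compounds
F1 | step 10 | methyl (5S,6S,7S)-8-[3-bromo-5-((2Z,5Z)-octa-2,5-dien-1-yl)furan-2-yl]-5,6-(isopropylidenedioxy)-7-(triethylsilyloxy)octanoate | CC/C=C\C/C=C\Cc1cc(Br)c(o1)C[C@H](O[Si](CC)(CC)CC)[C@H]2OC(C)(C)O[C@H]2CCCC(=O)OC
F2 | step 10 | furan endoperoxide (2,3,7-trioxabicyclo[2.2.1]hept-5-ene) of F1, bridgehead epimers | CC/C=C\C/C=C\CC12C=C(Br)C(C[C@H](O[Si](CC)(CC)CC)[C@H]3OC(C)(C)O[C@H]3CCCC(=O)OC)(OO1)O2
F3 | step 10 | cis-enedione, methyl (5S,6S,7S,14Z,17Z)-10-bromo-5,6-(isopropylidenedioxy)-9,12-dioxo-7-(triethylsilyloxy)icosa-10,14,17-trienoate (carbonyls cis on C10=C11) | CC/C=C\C/C=C\CC(=O)/C=C(Br)\C(=O)C[C@H](O[Si](CC)(CC)CC)[C@H]1OC(C)(C)O[C@H]1CCCC(=O)OC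
F4 | step 10 | 7-O-triethylsilyl ether of 21 | CC/C=C\C/C=C\C[C@@]1(O)C=C(Br)C(=O)[C@@H]1[C@H](O[Si](CC)(CC)CC)[C@H]2OC(C)(C)O[C@H]2CCCC(=O)OC
F5 | step 11 | cyclic 7,12-O-phenylboronate of 21 | CC/C=C\C/C=C\C[C@@]1(OB(c3ccccc3)O4)C=C(Br)C(=O)[C@@H]1[C@H]4[C@H]2OC(C)(C)O[C@H]2CCCC(=O)OC
F6 | step 4 | 2-[(2Z,5Z)-octa-2,5-dien-1-yl]furan | CC/C=C\C/C=C\Cc1ccco1
F7 | step 4 | 2-bromo-5-[(2Z,5Z)-octa-2,5-dien-1-yl]furan | CC/C=C\C/C=C\Cc1ccc(Br)o1
F8 | step 4 | [3-bromo-5-((2Z,5Z)-octa-2,5-dien-1-yl)furan-2-yl]lithium | CC/C=C\C/C=C\Cc1cc(Br)c([Li])o1
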